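## Retrosynthetic overview

1. Target ⇒ racemic 2-farnesyl ketone: cut the C2–OH bond of the hemiketal (the only stereocentre). It is made last, by catalytic enantioselective oxygen transfer to the enol.
2. 2-Farnesyl ketone ⇒ 6-hydroxybenzofuran-3(2H)-one + (2E,6E)-farnesyl bromide: C2–C1' bond by C-alkylation of the phenoxide/enolate dianion, without protecting groups.
3. Farnesyl bromide ⇒ (2E,6E)-farnesol (mesylate, then bromide).
4. No ring is formed: benzene ring A and furanone ring B are bought together in the benzofuranone, and all three alkenes come from farnesol.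

Assumption: the (2R) hemiketal is configurationally stable under neutral or weakly acidic aprotic conditions at or below room temperature (ring-opening to the 1,2-diketone is slow), so it is made last and never meets base; the sense of induction of the new step is not predictable, so the (S)-acid written is exchanged for the (R)-acid if the first run gives (2S).

## Route

Step 1
Reactants: 1 (2E,6E)-farnesol
Product: 3 (2E,6E)-farnesyl bromide, via (2E,6E)-farnesyl mesylate 2 (not isolated)
Conditions: MsCl, Et3N, THF, −45 °C; then LiBr, THF, 0 °C; used crude the same day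
Reagents that add atoms: lithium bromide, [Li+].[Br-]
Why: Mesylation followed by SN2 bromide exchange at the primary allylic carbon at low temperature avoids allylic transposition and E/Z erosion; no stereocentre is involved.

Step 2
Reactants: 4 6-hydroxy-1-benzofuran-3(2H)-one; 3 (2E,6E)-farnesyl bromide
Product: 6 rac-6-hydroxy-2-[(2E,6E)-3,7,11-trimethyldodeca-2,6,10-trien-1-yl]-1-benzofuran-3(2H)-one (2-farnesyl ketone; racemic at C2), via dilithium 1-benzofuran-3,6-diolate 5 (not isolated)
Conditions: 4 (1.5 equiv) added to LiN(SiMe3)2 (3.1 equiv), THF, −78 °C; then 3 (1.0 equiv), −78 to −30 °C; AcOH quench at −78 °C; Ar, degassed solvents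
Reagents that add atoms: none
Why: Dianion alkylation, in which the last-formed and most basic site (C2 of the enolate) reacts first, the lithium counter-ion in THF and the soft allylic bromide favour C- over O-alkylation, SN2 at the primary carbon keeps the 2E geometry, and excess dianion limits dialkylation; C2 is formed racemic, which the next step needs.

Step 3
Reactants: 6 rac-6-hydroxy-2-[(2E,6E)-3,7,11-trimethyldodeca-2,6,10-trien-1-yl]-1-benzofuran-3(2H)-one
Product: 9 (2R)-2,6-dihydroxy-2-[(2E,6E)-3,7,11-trimethyldodeca-2,6,10-trien-1-yl]-1-benzofuran-3(2H)-one (target), via enol tautomer 7 (not isolated), via aminoxy ketone 8 (not isolated)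
Conditions: (S)-3,3'-bis(2,4,6-triisopropylphenyl)-1,1'-binaphthyl-2,2'-diyl hydrogen phosphate (5 mol %), PhNO (2.3 equiv, added over 6 h), toluene (0.05 M), 0 °C, Ar, dark; then filtration through silica and chromatography with neutral eluent
Reagents that add atoms: nitrosobenzene, O=Nc1ccccc1
Why: Proposed new method: chiral-phosphoric-acid enol catalysis applied to a 2-alkylbenzofuran-3(2H)-one to create a hemiketal C–O stereocentre, which has not been shown for this substrate class; the acid speeds tautomerism of 6 to the aromatic 3-hydroxybenzofuran 7 and holds it in a two-point hydrogen-bonded array (P=O···H–O of the enol, P–OH···N of PhNO), so C2 attacks the nitroso oxygen on the face left open by the triisopropylphenyl walls (O-selective nitroso aldol, sets C2, racemic 6 converges through planar 7); a second PhNO then cleaves the N–O bond of 8 to give the free OH and azoxybenzene without base; PhNO kept at low concentration at 0 °C should react much faster with the catalyst-bound enol than by ene reaction with the three trisubstituted alkenes, and the weak acid does not protonate them; closest known reaction type: chiral-phosphoric-acid-catalysed α-hydroxylation and α-amination of α-branched cyclic ketones with nitrosoarenes or azodicarboxylates, and acid-catalysed α-hydroxylation of β-dicarbonyls with nitrosobenzene.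

## Compound list

1 | (2E,6E)-farnesol | CC(C)=CCC/C(C)=C/CC/C(C)=C/CO | starting material
2 | (2E,6E)-farnesyl methanesulfonate | CC(C)=CCC/C(C)=C/CC/C(C)=C/COS(C)(=O)=O | intermediate
3 | (2E,6E)-farnesyl bromide | CC(C)=CCC/C(C)=C/CC/C(C)=C/CBr | intermediate
4 | 6-hydroxy-1-benzofuran-3(2H)-one | O=C1COc2cc(O)ccc12 | starting material
5 | dilithium 1-benzofuran-3,6-diolate | [Li+].[Li+].[O-]c1coc2cc([O-])ccc12 | intermediate
6 | rac-6-hydroxy-2-[(2E,6E)-3,7,11-trimethyldodeca-2,6,10-trien-1-yl]-1-benzofuran-3(2H)-one | CC(C)=CCC/C(C)=C/CC/C(C)=C/CC1Oc2cc(O)ccc2C1=O | intermediate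
7 | 2-[(2E,6E)-3,7,11-trimethyldodeca-2,6,10-trien-1-yl]-1-benzofuran-3,6-diol (enol tautomer of 6) | CC(C)=CCC/C(C)=C/CC/C(C)=C/Cc1oc2cc(O)ccc2c1O | intermediate
8 | (2S)-6-hydroxy-2-[(phenylamino)oxy]-2-[(2E,6E)-3,7,11-trimethyldodeca-2,6,10-trien-1-yl]-1-benzofuran-3(2H)-one (same spatial arrangement as 9; descriptor changes by priority only) | CC(C)=CCC/C(C)=C/CC/C(C)=C/C[C@@]1(ONc3ccccc3)Oc2cc(O)ccc2C1=O | intermediate
9 | (2R)-2,6-dihydroxy-2-[(2E,6E)-3,7,11-trimethyldodeca-2,6,10-trien-1-yl]-1-benzofuran-3(2H)-one | CC(C)=CCC/C(C)=C/CC/C(C)=C/C[C@@]1(O)Oc2cc(O)ccc2C1=O | target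

## Step count and risks

Total steps: 3. Longest linear sequence: 3 (1 → 3 → 6 → 9); 4 enters at step 2.

Most likely to fail is step 3, the new enantioselective hydroxylation. The risks are low ee, slow enolisation of the electron-rich ketone, nitroso-ene reaction on the side chain, and acid-catalysed ring-opening that racemises 9. The fallback is known reagent-controlled asymmetric enolate hydroxylation and sets out from 6. NaN(SiMe3)2 (2.2 equiv) in THF at −78 °C gives the disodium 2-[(2E,6E)-farnesyl]-1-benzofuran-3,6-diolate F1. This is treated at −78 °C with the enantiopure [(8,8-dichlorocamphoryl)sulfonyl]oxaziridine antipode that delivers (2R) (both antipodes are sold) and quenched cold with AcOH. It comes back to the route at 9; the ee can be raised by chiral-phase HPLC.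

Second is step 2, the dianion alkylation. The risks are a poorly soluble dianion, O-alkylation to the 3-farnesyloxybenzofuran, 2,2-dialkylation, and autoxidation of 6 at C2 in air. The fallback makes the C2–C1' bond at the aldehyde oxidation level, where over- and O-alkylation cannot occur, and sets out from 1 and 4. MnO2 in hexane at room temperature oxidises 1 to (2E,6E)-farnesal F2. Condensation of F2 with 4 on neutral Al2O3 (CH2Cl2, room temperature, dark) gives the aurone-type dienone (2Z)-6-hydroxy-2-[(2E,6E)-3,7,11-trimethyldodeca-2,6,10-trien-1-ylidene]-1-benzofuran-3(2H)-one F3. Conjugate reduction with potassium tri-sec-butylborohydride, K[BH(s-Bu)3] (2.2 equiv, the first consumed by the phenol; THF, −78 °C, AcOH quench), follows. Hydride should add at the unhindered exocyclic CH rather than the fully substituted 1,6-terminus, giving the aromatic 3-oxidobenzofuran. The sequence comes back to the route at 6.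

Third is step 1, the bromide. The risks are decomposition and allylic transposition of 3 on concentration or storage. The fallback replaces it with a storable electrophile made by a different activation and sets out from 1. NCS and Me2S (CH2Cl2, −40 to 0 °C) give (2E,6E)-farnesyl chloride F4, which can be purified and kept. F4 alkylates dianion 5 in THF with DMPU at −40 to 0 °C and comes back to the route at 6.

Further compounds

F1 | step 3 | disodium 2-[(2E,6E)-3,7,11-trimethyldodeca-2,6,10-trien-1-yl]-1-benzofuran-3,6-diolate | [Na+].[Na+].CC(C)=CCC/C(C)=C/CC/C(C)=C/Cc1oc2cc([O-])ccc2c1[O-]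
F2 | step 2 | (2E,6E)-farnesal | CC(C)=CCC/C(C)=C/CC/C(C)=C/C=O
F3 | step 2 | (2Z)-6-hydroxy-2-[(2E,6E)-3,7,11-trimethyldodeca-2,6,10-trien-1-ylidene]-1-benzofuran-3(2H)-one | CC(C)=CCC/C(C)=C/CC/C(C)=C/C=C1\Oc2cc(O)ccc2C1=O
F4 | step 1 | (2E,6E)-farnesyl chloride | CC(C)=CCC/C(C)=C/CC/C(C)=C/CCl
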